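**Retrosynthetic overview**
1. Rings A (phenol) and B (anisole) carry the same 2-oxy-4,6-dibromo pattern. Ring B therefore enters ready-made as 2,4-dibromo-6-methoxyphenol, and only ring A is built, last and as the free phenol, so no protecting group is needed.
2. Ring A is cut at C1–C2 (6π-electrocyclization of a dienylketene) and at C3–C4 (Wolff shift). This leads back to the (3E,5Z)-dienyl diazomethyl ketone 10, and from there to acid 7 and TMSCHN2 (which supplies C3).
3. The strategy rests on this feature: the aryloxy carbon C1, C6–Br, C5–H and C4–Br of ring A are C6, C5, C4 and C3 of 3,5-dibromo-2H-pyran-2-one, and C2 (C–OH) is its carbonyl carbon. The pyrone ring fixes the cis C4=C5 alkene that the closure needs.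
4. The hindered diaryl ether C–O bond is made first, as a vinyl ether, by 1,6-addition of the ring B aryloxide to C6 of the pyrone with ring opening.

Key step: step 4

Remark on the chemistry: the target has no stereocentre; because its rings differ only in OH against OMe, the phenol set free by the ring closure is the target itself. Compound 3 is taken as a catalogue compound.

**Step 1**
Reactants: 1 2-methoxyphenol (guaiacol)
Product: 2 2,4-dibromo-6-methoxyphenol
Conditions: NBS (2.05 equiv), MeCN, 0 °C to rt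
Reagents that add atoms: N-bromosuccinimide, O=C1CCC(=O)N1Br
Why: Electrophilic aromatic bromination in which the free hydroxyl is the strongest director, so bromine should enter para (C4) and then ortho (C6) to it rather than para or ortho to the methoxy group.

**Step 2**
Reactants: 2 2,4-dibromo-6-methoxyphenol; 3 3,5-dibromo-2H-pyran-2-one
Product: 7 (2E,4Z)-2,4-dibromo-5-(2,4-dibromo-6-methoxyphenoxy)penta-2,4-dienoic acid, via potassium aryloxide 4 (not isolated), via pyranolate adduct 5 (not isolated), via potassium dienoate 6 (not isolated)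
Conditions: KOt-Bu (0.98 equiv), THF, 0 °C; then 3 (1.0 equiv), 18-crown-6 (10 mol %), THF–DMF, −20 °C to rt; cold 1 M HCl to pH 2, EtOAc; used without storage
Reagents that add atoms: potassium tert-butoxide, CC(C)(C)[O-].[K+] (supplies only the potassium of 4, 5 and 6; 7 holds no atom of it)
Why: Proposed new method: the aryloxide should add in 1,6-fashion to C6 of 3 (the δ-carbon of the dienoate, acetal-like and further activated by the C5 bromine) to give dienolate 5, which breaks its C6–O1 bond with expulsion of the much better leaving carboxylate (E1cB, equivalently an oxa-6π ring opening with the aryloxy group turning outward, hence 4Z), so that the former C3=C4 bond of the ring stays cis (2E) while acyl attack at C2 remains reversible for an aryloxide; the closest known reactions are the 1,6-addition with ring opening of coumalate esters by alkoxides and amines and of 2H-pyran-2-one by Grignard reagents to (2Z)-dienoic acids.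

**Step 3**
Reactants: 7 (2E,4Z)-2,4-dibromo-5-(2,4-dibromo-6-methoxyphenoxy)penta-2,4-dienoic acid; 8 (trimethylsilyl)diazomethane
Product: 10 (3E,5Z)-3,5-dibromo-6-(2,4-dibromo-6-methoxyphenoxy)-1-diazohexa-3,5-dien-2-one, via acid chloride 9 (not isolated)
Conditions: Me2C=C(Cl)NMe2 (1.05 equiv), CH2Cl2, 0 °C to rt; then 8 (2.2 equiv, 2 M in hexanes), THF–MeCN (1:1), 0 °C, dark; concentrate, chromatography on Et3N-deactivated silica
Reagents that add atoms: 1-chloro-N,N,2-trimethylprop-1-en-1-amine, CC(C)=C(Cl)N(C)C (supplies only the chlorine of 9; the CHN2 unit of 10 comes from reactant 8)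
Why: Arndt–Eistert-type acylation in which the chloroenamine makes acyl chloride 9 without releasing HCl (which could re-close the lactone with loss of 2) and C-acylation of the diazoalkane followed by loss of Me3SiCl gives the diazomethyl ketone, dipolar cycloaddition to the C2=C3 bond being slowed by its α-bromine and β-substituent.

**Step 4**
Reactants: 10 (3E,5Z)-3,5-dibromo-6-(2,4-dibromo-6-methoxyphenoxy)-1-diazohexa-3,5-dien-2-one
Product: 13 3,5-dibromo-2-(2,4-dibromo-6-methoxyphenoxy)phenol (target), via dienylketene 11 (not isolated), via cyclohexadienone 12 (not isolated)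
Conditions: hν (450 nm LEDs), degassed PhMe (0.005 M), 20 °C; then 40 °C, dark
Reagents that add atoms: none
Why: Excitation of the diazomethyl ketone (s-Z conformer) should expel N2 with concerted 1,2-shift of the dienyl carbon C4 from C2 to C3 (Wolff rearrangement), giving dienylketene 11 with both alkene geometries retained. Ring A then closes by a thermal disrotatory 6π-electrocyclization of the C2=C3, C4=C5 and C6=C1 bonds that forms C1–C2 and gives cyclohexa-2,4-dienone 12, which enolizes (C1–H to O) to the aromatic phenol 13. The closest known reactions are the photochemical Wolff rearrangement of α,β-unsaturated diazoketones to vinylketenes and the dienylketene-to-phenol closure that ends the Danheiser and Dötz benzannulations. No stereocentre survives, since the sp3 C1 of 12 is racemic and is lost on aromatization. The step needs a cis C4=C5 bond, which is inherited from the C3=C4 bond of the pyrone ring, and it needs rearrangement to outrun carbene chemistry and ring closure to outrun ketene capture, which the s-Z diazomethyl ketone, metal-free direct irradiation and a dilute nucleophile-free medium should secure. Light of 450 nm should be absorbed only by the conjugated diazoketone, so the four C–Br bonds and the product should stay unexcited.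

**Compound list**
1 | 2-methoxyphenol (guaiacol) | COc1ccccc1O | starting material
2 | 2,4-dibromo-6-methoxyphenol | COc1cc(Br)cc(Br)c1O | intermediate
3 | 3,5-dibromo-2H-pyran-2-one | O=C1OC=C(Br)C=C1Br | starting material
4 | potassium 2,4-dibromo-6-methoxyphenolate | [K+].[O-]c1c(OC)cc(Br)cc1Br | intermediate (not isolated)
5 | potassium 3,5-dibromo-6-(2,4-dibromo-6-methoxyphenoxy)-6H-pyran-2-olate (racemic) | [K+].[O-]C1=C(Br)C=C(Br)C(Oc2c(OC)cc(Br)cc2Br)O1 | intermediate (not isolated)
6 | potassium (2E,4Z)-2,4-dibromo-5-(2,4-dibromo-6-methoxyphenoxy)penta-2,4-dienoate | [K+].[O-]C(=O)/C(Br)=C\C(Br)=C\Oc1c(OC)cc(Br)cc1Br | intermediate (not isolated)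
7 | (2E,4Z)-2,4-dibromo-5-(2,4-dibromo-6-methoxyphenoxy)penta-2,4-dienoic acid | OC(=O)/C(Br)=C\C(Br)=C\Oc1c(OC)cc(Br)cc1Br | intermediate
8 | (trimethylsilyl)diazomethane | C[Si](C)(C)C=[N+]=[N-] | starting material
9 | (2E,4Z)-2,4-dibromo-5-(2,4-dibromo-6-methoxyphenoxy)penta-2,4-dienoyl chloride | ClC(=O)/C(Br)=C\C(Br)=C\Oc1c(OC)cc(Br)cc1Br | intermediate (not isolated)
10 | (3E,5Z)-3,5-dibromo-6-(2,4-dibromo-6-methoxyphenoxy)-1-diazohexa-3,5-dien-2-one | [N-]=[N+]=CC(=O)/C(Br)=C\C(Br)=C\Oc1c(OC)cc(Br)cc1Br | intermediate (key-step precursor)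
11 | (3E,5Z)-3,5-dibromo-6-(2,4-dibromo-6-methoxyphenoxy)hexa-1,3,5-trien-1-one | O=C=C/C(Br)=C\C(Br)=C\Oc1c(OC)cc(Br)cc1Br | intermediate (not isolated)
12 | 3,5-dibromo-6-(2,4-dibromo-6-methoxyphenoxy)cyclohexa-2,4-dien-1-one (racemic) | O=C1C=C(Br)C=C(Br)C1Oc1c(OC)cc(Br)cc1Br | intermediate (not isolated)
13 | 3,5-dibromo-2-(2,4-dibromo-6-methoxyphenoxy)phenol | COc1cc(Br)cc(Br)c1Oc1c(O)cc(Br)cc1Br | target

**Total step count:** 4. **Longest linear sequence:** 4 steps (1 → 2 → 7 → 10 → 13).

**Steps most likely to fail**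

Step 2 (Proposed new method). The hindered, weakly nucleophilic aryloxide may add too slowly at C6, so that acyl attack at C2 or conjugate addition at C4 followed by loss of HBr (cine substitution) consumes the pyrone instead of opening it. The fallback uses known chemistry only, sets out from 2 and comes back at 7. Amine-catalysed conjugate addition of 2 to ethyl propiolate (DABCO, CH2Cl2) should give ethyl (E)-3-(2,4-dibromo-6-methoxyphenoxy)prop-2-enoate F1. Addition of Br2 (CH2Cl2, 0 °C) gives ethyl 2,3-dibromo-3-(2,4-dibromo-6-methoxyphenoxy)propanoate F2, and Et3N then eliminates HBr to ethyl (Z)-2-bromo-3-(2,4-dibromo-6-methoxyphenoxy)prop-2-enoate F3. Reduction with i-Bu2AlH (CH2Cl2, −78 °C) gives (Z)-2-bromo-3-(2,4-dibromo-6-methoxyphenoxy)prop-2-en-1-ol F4, and MnO2 (CH2Cl2) oxidizes it to (Z)-2-bromo-3-(2,4-dibromo-6-methoxyphenoxy)prop-2-enal F5. An E-selective Horner–Wadsworth–Emmons reaction with methyl 2-[bis(2,2,2-trifluoroethoxy)phosphoryl]-2-bromoacetate (KOt-Bu, 18-crown-6, THF, −78 °C) places the ester cis to C4 and gives methyl (2E,4Z)-2,4-dibromo-5-(2,4-dibromo-6-methoxyphenoxy)penta-2,4-dienoate F6. LiOH (THF–water, 0 °C) then gives 7.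

Step 4. The C4=C5 bond may photoisomerize before N2 is lost (a trans ketene cannot close), ketene 11 may be captured by phenol already formed, or C–Br bonds may be cleaved by light. The fallback leaves ketene chemistry and makes the diaryl ether directly; it sets out from 2 and comes back at 13. Nucleophilic aromatic substitution of 2 on 3,5-dibromo-2-fluorobenzaldehyde (O=Cc1cc(Br)cc(Br)c1F; K2CO3, DMAc, 90 °C) should give 3,5-dibromo-2-(2,4-dibromo-6-methoxyphenoxy)benzaldehyde F7. Baeyer–Villiger oxidation (mCPBA, CH2Cl2, 40 °C) gives 3,5-dibromo-2-(2,4-dibromo-6-methoxyphenoxy)phenyl formate F8, and methanolysis (K2CO3, MeOH, rt) gives 13.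

Step 3. The diazoalkane may undergo 1,3-dipolar cycloaddition to the acyl-activated C2=C3 bond of 9, or acylation at the hindered α-bromo acyl chloride may be too slow. The fallback avoids any diazoalkane and installs the diazo group by diazo transfer; it sets out from 7 and comes back at 10. Coupling of 7 with N,O-dimethylhydroxylamine (EDC·HCl, HOBt, i-Pr2NEt, CH2Cl2) gives (2E,4Z)-2,4-dibromo-5-(2,4-dibromo-6-methoxyphenoxy)-N-methoxy-N-methylpenta-2,4-dienamide F9. MeMgBr (THF, −78 to 0 °C) gives (3E,5Z)-3,5-dibromo-6-(2,4-dibromo-6-methoxyphenoxy)hexa-3,5-dien-2-one F10. Its enolate (LiN(SiMe3)2, THF, −78 °C) is acylated with CF3CO2CH2CF3 to (5E,7Z)-5,7-dibromo-8-(2,4-dibromo-6-methoxyphenoxy)-1,1,1-trifluoroocta-5,7-diene-2,4-dione F11. Detrifluoroacetylative diazo transfer (MsN3, Et3N, water, MeCN) then gives 10.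

**Further compounds**
F1 | step 2 | ethyl (E)-3-(2,4-dibromo-6-methoxyphenoxy)prop-2-enoate | CCOC(=O)/C=C/Oc1c(OC)cc(Br)cc1Br
F2 | step 2 | ethyl 2,3-dibromo-3-(2,4-dibromo-6-methoxyphenoxy)propanoate (racemic, diastereomer mixture) | CCOC(=O)C(Br)C(Br)Oc1c(OC)cc(Br)cc1Br
F3 | step 2 | ethyl (Z)-2-bromo-3-(2,4-dibromo-6-methoxyphenoxy)prop-2-enoate | CCOC(=O)/C(Br)=C/Oc1c(OC)cc(Br)cc1Br
F4 | step 2 | (Z)-2-bromo-3-(2,4-dibromo-6-methoxyphenoxy)prop-2-en-1-ol | OC/C(Br)=C/Oc1c(OC)cc(Br)cc1Br
F5 | step 2 | (Z)-2-bromo-3-(2,4-dibromo-6-methoxyphenoxy)prop-2-enal | O=C/C(Br)=C/Oc1c(OC)cc(Br)cc1Br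
F6 | step 2 | methyl (2E,4Z)-2,4-dibromo-5-(2,4-dibromo-6-methoxyphenoxy)penta-2,4-dienoate | COC(=O)/C(Br)=C\C(Br)=C\Oc1c(OC)cc(Br)cc1Br
F7 | step 4 | 3,5-dibromo-2-(2,4-dibromo-6-methoxyphenoxy)benzaldehyde | O=Cc1cc(Br)cc(Br)c1Oc1c(OC)cc(Br)cc1Br
F8 | step 4 | 3,5-dibromo-2-(2,4-dibromo-6-methoxyphenoxy)phenyl formate | O=COc1cc(Br)cc(Br)c1Oc1c(OC)cc(Br)cc1Br
F9 | step 3 | (2E,4Z)-2,4-dibromo-5-(2,4-dibromo-6-methoxyphenoxy)-N-methoxy-N-methylpenta-2,4-dienamide | CON(C)C(=O)/C(Br)=C\C(Br)=C\Oc1c(OC)cc(Br)cc1Br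
F10 | step 3 | (3E,5Z)-3,5-dibromo-6-(2,4-dibromo-6-methoxyphenoxy)hexa-3,5-dien-2-one | CC(=O)/C(Br)=C\C(Br)=C\Oc1c(OC)cc(Br)cc1Br
F11 | step 3 | (5E,7Z)-5,7-dibromo-8-(2,4-dibromo-6-methoxyphenoxy)-1,1,1-trifluoroocta-5,7-diene-2,4-dione | O=C(CC(=O)/C(Br)=C\C(Br)=C\Oc1c(OC)cc(Br)cc1Br)C(F)(F)F
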